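**Plan**
1. Numbering and enabling feature: unit 1 is the 5,7-dihydroxyflavanone (benzo ring A, pyranone ring C with O1 to C8a, pendant ring B C1' to C6'); unit 2 is the 5-hydroxy-7-methoxyflavanone (benzo ring D, pyranone ring F, double-primed atoms, pendant ring E); the units are joined C3'–C8''. Ring B is a 1,3,4-trisubstituted benzene (C2 on C1', C8'' on C3', oxygen on C4'), the pattern of methyl coumalate after loss of CO2 and uptake of an aryl ynol ether.
2. Cuts, in retrosynthetic order: five O–benzyl bonds; ring C at O1–C2 and C2–C3 (ring B aldehyde plus ring A β-ketoester); ring F at the C2''–ring E bond, then at O1''–C2'', C2''–C3'' and C4''–C4a'' (chromone from an acetylated ring D); ring B at C2'–C3' and C4'–C5' (methyl coumalate plus a ring D siloxyalkyne).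
3. Forward order: aldehyde to alkyne to siloxyalkyne; ring B by cycloaddition with loss of CO2; acetylation of ring D; two chelation-controlled demethylations with chromone closure between them; ring F flavanone; ester to aldehyde; ring C; hydrogenolysis.
4. Stereochemistry: C2'' (S) comes from ligand-controlled rhodium-catalysed 1,4-arylation of the chromone; C2 (S) comes from a chiral-thiourea-catalysed oxa-Michael closure; no enolising base is used after either centre is set.

Key step: step 3

Assumption 1: the target defines no axial configuration at the C3'–C8'' bond (three ortho oxygen substituents), so the axis is taken as rotating at ambient temperature and rotamers are not treated as separate compounds.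
Assumption 2: the sense of induction of the rhodium catalyst is taken from its parent series; the antipodal ligand (step 9) would be used if a model substrate shows the opposite sense. The pseudoenantiomer of the thiourea that delivers 27 (step 15) is fixed by a trial on a model substrate.

**Step 1**
Reactants: 1 2,4,6-trimethoxybenzaldehyde
Product: 3 2-ethynyl-1,3,5-trimethoxybenzene, via diazoalkene 2 (not isolated)
Conditions: dimethyl (1-diazo-2-oxopropyl)phosphonate (1.5 equiv), K2CO3 (2.5 equiv), MeOH, 0 °C to rt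
Reagents that add atoms: dimethyl (1-diazo-2-oxopropyl)phosphonate, CC(=O)C(=[N+]=[N-])P(=O)(OC)OC
Why: Seyferth–Gilbert homologation with the Ohira–Bestmann reagent: methanolysis of the reagent releases the diazomethylphosphonate anion, which olefinates the non-enolisable aldehyde, and the diazoalkene loses N2 with 1,2-hydrogen shift to give the terminal alkyne.

**Step 2**
Reactants: 3 2-ethynyl-1,3,5-trimethoxybenzene
Product: 6 triisopropyl{[(2,4,6-trimethoxyphenyl)ethynyl]oxy}silane, via lithium acetylide 4 (not isolated), via lithium ynolate 5 (not isolated)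
Conditions: LiN(SiMe3)2 (2.2 equiv), (CH3)3COOH (1.0 equiv), THF, −78 to 0 °C; then iPr3SiOSO2CF3 (1.5 equiv), −78 to 0 °C
Reagents that add atoms: lithium tert-butyl peroxide, CC(C)(C)OO[Li]; triisopropylsilyl trifluoromethanesulfonate, CC(C)[Si](OS(=O)(=O)C(F)(F)F)(C(C)C)C(C)C
Why: Oxidation of a lithium acetylide by electrophilic oxygen transfer from lithium tert-butyl peroxide gives the ynolate, and the hard, bulky silyl triflate traps it on oxygen (O-silylation of an ynolate), the triisopropylsilyl group being the one that makes siloxyalkynes isolable.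

**Step 3**
Reactants: 6 triisopropyl{[(2,4,6-trimethoxyphenyl)ethynyl]oxy}silane; 7 methyl coumalate (methyl 2-oxo-2H-pyran-5-carboxylate)
Product: 9 methyl 4-[(triisopropylsilyl)oxy]-3-(2,4,6-trimethoxyphenyl)benzoate, via bridged lactone 8 (not isolated)
Conditions: 6 (1.2 equiv), 7 (1.0 equiv), PhMe (degassed), 110 °C, sealed tube
Reagents that add atoms: none
Why: The electron-poor pyrone acts as the 4π component across its C3 and C6 and the electron-rich siloxyalkyne as the 2π component in an asynchronous inverse-electron-demand [4+2] cycloaddition, and the 2-oxabicyclo[2.2.2]octadienone 8 then loses CO2 irreversibly by retro-[4+2] reaction to leave ring B aromatic. The closest known reaction type is the cycloaddition–decarboxylation of coumalates and other acceptor-substituted 2-pyrones with ketene acetals, enol ethers, ynamines and other donor-substituted alkynes. Ring B is closed by intermolecular cycloaddition, which forms C2'–C3' and C4'–C5' in one operation, followed by cycloreversion. No stereocentre is formed. The step needs regioselectivity: oxygen polarises the ynol ether so that the carbon carrying ring D is the nucleophilic terminus, and it pairs with pyrone C6, the position conjugated to both the ester and the lactone carbonyl, which places the silyloxy group para and ring D meta to the ester. The triisopropylsilyl group suppresses rearrangement to a silylketene at this temperature, and the hindered biaryl bond is inherited from the aryl–alkyne bond.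

**Step 4**
Reactants: 9 methyl 4-[(triisopropylsilyl)oxy]-3-(2,4,6-trimethoxyphenyl)benzoate
Product: 10 methyl 3-(3-acetyl-2,4,6-trimethoxyphenyl)-4-[(triisopropylsilyl)oxy]benzoate
Conditions: AcCl (1.3 equiv), SnCl4 (1.3 equiv), CH2Cl2, −40 to 0 °C
Reagents that add atoms: acetyl chloride, CC(=O)Cl
Why: Friedel–Crafts acylation takes place at one of the two equivalent free positions of the phloroglucinol-type ring D, each activated by two ortho and one para methoxy group, while ring B is far less nucleophilic and the first acetyl group shuts down a second acylation.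

**Step 5**
Reactants: 10 methyl 3-(3-acetyl-2,4,6-trimethoxyphenyl)-4-[(triisopropylsilyl)oxy]benzoate
Product: 12 methyl 3-(3-acetyl-2-hydroxy-4,6-dimethoxyphenyl)-4-[(triisopropylsilyl)oxy]benzoate, via dichloroboron chelate 11 (not isolated)
Conditions: BCl3 (1.2 equiv), CH2Cl2, −78 to 0 °C; aq. HCl work-up
Reagents that add atoms: none
Why: Chelation-controlled ortho-demethylation: BCl3 bound to the ketone cleaves one flanking methyl ether through a six-membered boron chelate, and the ether wedged between the acetyl group and the biaryl bond should go first because it is twisted out of conjugation (more basic, strain relieved on cleavage), as in the known preferential cleavage of buttressed ortho-methoxy groups in polymethoxyacetophenones.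

**Step 6**
Reactants: 12 methyl 3-(3-acetyl-2-hydroxy-4,6-dimethoxyphenyl)-4-[(triisopropylsilyl)oxy]benzoate
Product: 14 methyl 3-(5,7-dimethoxy-4-oxo-4H-chromen-8-yl)-4-[(triisopropylsilyl)oxy]benzoate, via enaminone 13 (not isolated)
Conditions: Me2NCH(OMe)2 (3 equiv), PhMe, 100 °C; then conc. HCl, CH2Cl2, 40 °C
Reagents that add atoms: N,N-dimethylformamide dimethyl acetal, COC(OC)N(C)C
Why: Enaminone formation at the methyl ketone followed by acid-mediated addition–elimination of the ortho phenol (loss of dimethylamine) is the standard chromone synthesis from 2-hydroxyacetophenones, and since only the C8a'' oxygen is free the biaryl bond is fixed at C8''.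

**Step 7**
Reactants: 14 methyl 3-(5,7-dimethoxy-4-oxo-4H-chromen-8-yl)-4-[(triisopropylsilyl)oxy]benzoate
Product: 16 methyl 3-(5-hydroxy-7-methoxy-4-oxo-4H-chromen-8-yl)-4-[(triisopropylsilyl)oxy]benzoate, via dichloroboron chelate 15 (not isolated)
Conditions: BCl3 (1.5 equiv), CH2Cl2, −78 to 0 °C; aq. HCl work-up
Reagents that add atoms: none
Why: Peri-selective demethylation: the C5'' methyl ether is cleaved through its chelate with the C4'' carbonyl, whereas the C7'' methyl ether cannot chelate and stays, the usual selectivity for 5,7-dimethoxychromones.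

**Step 8**
Reactants: 16 methyl 3-(5-hydroxy-7-methoxy-4-oxo-4H-chromen-8-yl)-4-[(triisopropylsilyl)oxy]benzoate
Product: 18 methyl 4-(benzyloxy)-3-[5-(benzyloxy)-7-methoxy-4-oxo-4H-chromen-8-yl]benzoate, via diphenol 17 (not isolated)
Conditions: Bu4NF (1.1 equiv), THF, 0 °C; then BnBr (3 equiv), K2CO3 (3 equiv), DMF, 60 °C
Reagents that add atoms: benzyl bromide, BrCc1ccccc1
Why: Fluoride desilylation followed by Williamson etherification exchanges the silyl ether for a benzyl ether and caps the chelated C5'' phenol, giving protecting groups that withstand hydride and acid and leave together in one neutral hydrogenolysis.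

**Step 9**
Reactants: 18 methyl 4-(benzyloxy)-3-[5-(benzyloxy)-7-methoxy-4-oxo-4H-chromen-8-yl]benzoate; 19 [4-(benzyloxy)phenyl]boronic acid
Product: 20 methyl 4-(benzyloxy)-3-{(2S)-5-(benzyloxy)-2-[4-(benzyloxy)phenyl]-7-methoxy-4-oxochroman-8-yl}benzoate
Conditions: [Rh(OH)(cod)]2 (2.5 mol %; cod = 1,5-cyclooctadiene), (S)-MeO-F12-BIPHEP (5.5 mol %), 19 (2.0 equiv, in portions), PhMe/H2O (10:1), 30 °C
Reagents that add atoms: none
Why: Hayashi–Miyaura asymmetric 1,4-addition: the aryl group passes from boron to a hydroxo complex of monovalent rhodium carrying an electron-poor atropisomeric bisphosphine, the aryl–rhodium species adds across C2''=C3'' on the face chosen by the ligand (2''S), and hydrolysis of the rhodium enolate releases the flavanone, a reaction class established for 5,7-dioxygenated chromones.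

**Step 10**
Reactants: 20 methyl 4-(benzyloxy)-3-{(2S)-5-(benzyloxy)-2-[4-(benzyloxy)phenyl]-7-methoxy-4-oxochroman-8-yl}benzoate
Product: 21 (2S)-5-(benzyloxy)-8-[2-(benzyloxy)-5-(hydroxymethyl)phenyl]-2-[4-(benzyloxy)phenyl]-7-methoxychroman-4-ol (C4'' epimers)
Conditions: LiAlH4 (2.5 equiv), THF, −20 to 0 °C; neutral aqueous work-up
Reagents that add atoms: none
Why: Hydride reduction takes the ester to the benzylic alcohol and the ring F ketone to the flavan-4-ol (its new carbinol centre is erased in the next step), and carbonyl addition outruns enolisation, so C2'' is not touched.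

**Step 11**
Reactants: 21 (2S)-5-(benzyloxy)-8-[2-(benzyloxy)-5-(hydroxymethyl)phenyl]-2-[4-(benzyloxy)phenyl]-7-methoxychroman-4-ol
Product: 22 4-(benzyloxy)-3-{(2S)-5-(benzyloxy)-2-[4-(benzyloxy)phenyl]-7-methoxy-4-oxochroman-8-yl}benzaldehyde
Conditions: Dess–Martin periodinane (3 equiv), NaHCO3 (8 equiv), CH2Cl2, 0 °C to rt
Reagents that add atoms: none
Why: Dess–Martin oxidation converts both benzylic alcohols under buffered, non-basic conditions, restoring the ring F ketone and delivering the ring B aldehyde without exposing C2'' to ring-opening base.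

**Step 12**
Reactants: 23 2',4',6'-trihydroxyacetophenone
Product: 24 1-[2,4-bis(benzyloxy)-6-hydroxyphenyl]ethan-1-one
Conditions: BnBr (2.05 equiv), K2CO3 (2.2 equiv), DMF, rt
Reagents that add atoms: benzyl bromide, BrCc1ccccc1
Why: Williamson etherification stops after two benzylations because the remaining phenol is locked in a hydrogen bond to the ketone and is much less nucleophilic.

**Step 13**
Reactants: 24 1-[2,4-bis(benzyloxy)-6-hydroxyphenyl]ethan-1-one
Product: 25 tert-butyl 3-[2,4-bis(benzyloxy)-6-hydroxyphenyl]-3-oxopropanoate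
Conditions: LiN(SiMe3)2 (3.3 equiv), THF, −78 to −20 °C; Boc2O (1.1 equiv), −78 to 0 °C; 1 M aq. HCl quench
Reagents that add atoms: di-tert-butyl dicarbonate, CC(C)(C)OC(=O)OC(=O)OC(C)(C)C
Why: Claisen-type C-acylation of the lithium phenoxide–enolate dianion, as in the amide-base acylations of 2-hydroxyacetophenones used to make 1,3-diketones, gives the β-ketoester, and the tert-butyl group prevents lactonisation to a 4-hydroxycoumarin.

**Step 14**
Reactants: 22 ring B aldehyde carrying the finished ring F flavanone; 25 tert-butyl 3-[2,4-bis(benzyloxy)-6-hydroxyphenyl]-3-oxopropanoate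
Product: 26 tert-butyl 2-[2,4-bis(benzyloxy)-6-hydroxybenzoyl]-3-(4-(benzyloxy)-3-{(2S)-5-(benzyloxy)-2-[4-(benzyloxy)phenyl]-7-methoxy-4-oxochroman-8-yl}phenyl)prop-2-enoate (E/Z mixture)
Conditions: piperidine (0.2 equiv), AcOH (0.2 equiv), 4 Å molecular sieves, PhMe, rt to 40 °C
Reagents that add atoms: none
Why: Knoevenagel condensation of the active methylene compound with the aldehyde under buffered amine catalysis, where the hindered, electron-rich ring F ketone does not compete and the buffer is too weak to open ring F.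

**Step 15**
Reactants: 26 alkylidene β-ketoester (E/Z mixture)
Product: 28 (2S)-5,7-bis(benzyloxy)-2-(4-(benzyloxy)-3-{(2S)-5-(benzyloxy)-2-[4-(benzyloxy)phenyl]-7-methoxy-4-oxochroman-8-yl}phenyl)chroman-4-one, via tert-butyl ester 27 (not isolated)
Conditions: 1-[3,5-bis(trifluoromethyl)phenyl]-3-(9-deoxy-epi-quinin-9-yl or 9-deoxy-epi-quinidin-9-yl)thiourea (10 mol %, pseudoenantiomer giving S at C2), PhMe, −25 °C; then TsOH·H2O (1 equiv), 80 °C
Reagents that add atoms: none
Why: Catalytic enantioselective intramolecular oxa-Michael addition (6-endo-trig): the thiourea binds the β-ketoester while the quinuclidine guides the phenol to one face of the alkylidene, setting C2 as S under catalyst control independently of the remote C2'' centre, and acid then removes the tert-butyl ester with decarboxylation without any enolising base.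

**Step 16**
Reactants: 28 penta-O-benzyl biflavanone
Product: 29 (2S)-5,7-dihydroxy-2-{4-hydroxy-3-[(2S)-5-hydroxy-2-(4-hydroxyphenyl)-7-methoxy-4-oxochroman-8-yl]phenyl}chroman-4-one (target)
Conditions: H2 (1 atm), Pd/C (10 wt % palladium on carbon), EtOAc/MeOH (1:1), rt
Reagents that add atoms: none
Why: Hydrogenolysis of the five aryl benzyl ethers over palladium on carbon is neutral, so neither flavanone centre can epimerise by ring opening, and the C7'' methyl ether is inert.

**Compound list**
1 | 2,4,6-trimethoxybenzaldehyde | COc1cc(OC)c(C=O)c(OC)c1 | starting material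
2 | 2-(2-diazoethenyl)-1,3,5-trimethoxybenzene | COc1cc(OC)c(C=C=[N+]=[N-])c(OC)c1 | intermediate (not isolated)
3 | 2-ethynyl-1,3,5-trimethoxybenzene | COc1cc(OC)c(C#C)c(OC)c1 | intermediate
4 | lithium (2,4,6-trimethoxyphenyl)acetylide | COc1cc(OC)c(C#C[Li])c(OC)c1 | intermediate (not isolated)
5 | lithium 2-(2,4,6-trimethoxyphenyl)ethynolate | COc1cc(OC)c(C#CO[Li])c(OC)c1 | intermediate (not isolated)
6 | triisopropyl{[(2,4,6-trimethoxyphenyl)ethynyl]oxy}silane | COc1cc(OC)c(C#CO[Si](C(C)C)(C(C)C)C(C)C)c(OC)c1 | intermediate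
7 | methyl coumalate (methyl 2-oxo-2H-pyran-5-carboxylate) | COC(=O)c1ccc(=O)oc1 | starting material
8 | methyl 3-oxo-8-[(triisopropylsilyl)oxy]-7-(2,4,6-trimethoxyphenyl)-2-oxabicyclo[2.2.2]octa-5,7-diene-6-carboxylate (racemic) | O=C1OC2C(C(=O)OC)=CC1C(O[Si](C(C)C)(C(C)C)C(C)C)=C2c1c(OC)cc(OC)cc1OC | intermediate (not isolated)
9 | methyl 4-[(triisopropylsilyl)oxy]-3-(2,4,6-trimethoxyphenyl)benzoate | COC(=O)c1ccc(O[Si](C(C)C)(C(C)C)C(C)C)c(-c2c(OC)cc(OC)cc2OC)c1 | intermediate
10 | methyl 3-(3-acetyl-2,4,6-trimethoxyphenyl)-4-[(triisopropylsilyl)oxy]benzoate | COC(=O)c1ccc(O[Si](C(C)C)(C(C)C)C(C)C)c(-c2c(OC)cc(OC)c(C(C)=O)c2OC)c1 | intermediate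
11 | methyl 3-{3-acetyl-2-[(dichloroboranyl)oxy]-4,6-dimethoxyphenyl}-4-[(triisopropylsilyl)oxy]benzoate | COC(=O)c1ccc(O[Si](C(C)C)(C(C)C)C(C)C)c(-c2c(OC)cc(OC)c(C(C)=O)c2OB(Cl)Cl)c1 | intermediate (not isolated)
12 | methyl 3-(3-acetyl-2-hydroxy-4,6-dimethoxyphenyl)-4-[(triisopropylsilyl)oxy]benzoate | COC(=O)c1ccc(O[Si](C(C)C)(C(C)C)C(C)C)c(-c2c(OC)cc(OC)c(C(C)=O)c2O)c1 | intermediate
13 | methyl 3-{3-[(2E)-3-(dimethylamino)prop-2-enoyl]-2-hydroxy-4,6-dimethoxyphenyl}-4-[(triisopropylsilyl)oxy]benzoate | COC(=O)c1ccc(O[Si](C(C)C)(C(C)C)C(C)C)c(-c2c(OC)cc(OC)c(C(=O)/C=C/N(C)C)c2O)c1 | intermediate (not isolated)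
14 | methyl 3-(5,7-dimethoxy-4-oxo-4H-chromen-8-yl)-4-[(triisopropylsilyl)oxy]benzoate | COC(=O)c1ccc(O[Si](C(C)C)(C(C)C)C(C)C)c(-c2c(OC)cc(OC)c3c(=O)ccoc23)c1 | intermediate
15 | methyl 3-{5-[(dichloroboranyl)oxy]-7-methoxy-4-oxo-4H-chromen-8-yl}-4-[(triisopropylsilyl)oxy]benzoate | COC(=O)c1ccc(O[Si](C(C)C)(C(C)C)C(C)C)c(-c2c(OC)cc(OB(Cl)Cl)c3c(=O)ccoc23)c1 | intermediate (not isolated)
16 | methyl 3-(5-hydroxy-7-methoxy-4-oxo-4H-chromen-8-yl)-4-[(triisopropylsilyl)oxy]benzoate | COC(=O)c1ccc(O[Si](C(C)C)(C(C)C)C(C)C)c(-c2c(OC)cc(O)c3c(=O)ccoc23)c1 | intermediate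
17 | methyl 4-hydroxy-3-(5-hydroxy-7-methoxy-4-oxo-4H-chromen-8-yl)benzoate | COC(=O)c1ccc(O)c(-c2c(OC)cc(O)c3c(=O)ccoc23)c1 | intermediate (not isolated)
18 | methyl 4-(benzyloxy)-3-[5-(benzyloxy)-7-methoxy-4-oxo-4H-chromen-8-yl]benzoate | COC(=O)c1ccc(OCc2ccccc2)c(-c2c(OC)cc(OCc3ccccc3)c3c(=O)ccoc23)c1 | intermediate
19 | [4-(benzyloxy)phenyl]boronic acid | OB(O)c1ccc(OCc2ccccc2)cc1 | starting material
20 | methyl 4-(benzyloxy)-3-{(2S)-5-(benzyloxy)-2-[4-(benzyloxy)phenyl]-7-methoxy-4-oxochroman-8-yl}benzoate | COc1cc(OCc2ccccc2)c2c(c1-c1cc(C(=O)OC)ccc1OCc1ccccc1)O[C@H](c1ccc(OCc3ccccc3)cc1)CC2=O | intermediate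
21 | (2S)-5-(benzyloxy)-8-[2-(benzyloxy)-5-(hydroxymethyl)phenyl]-2-[4-(benzyloxy)phenyl]-7-methoxychroman-4-ol (C4 epimers) | COc1cc(OCc2ccccc2)c2c(c1-c1cc(CO)ccc1OCc1ccccc1)O[C@H](c1ccc(OCc3ccccc3)cc1)CC2O | intermediate
22 | 4-(benzyloxy)-3-{(2S)-5-(benzyloxy)-2-[4-(benzyloxy)phenyl]-7-methoxy-4-oxochroman-8-yl}benzaldehyde | COc1cc(OCc2ccccc2)c2c(c1-c1cc(C=O)ccc1OCc1ccccc1)O[C@H](c1ccc(OCc3ccccc3)cc1)CC2=O | intermediate
23 | 2',4',6'-trihydroxyacetophenone | CC(=O)c1c(O)cc(O)cc1O | starting material
24 | 1-[2,4-bis(benzyloxy)-6-hydroxyphenyl]ethan-1-one | CC(=O)c1c(O)cc(OCc2ccccc2)cc1OCc1ccccc1 | intermediate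
25 | tert-butyl 3-[2,4-bis(benzyloxy)-6-hydroxyphenyl]-3-oxopropanoate | CC(C)(C)OC(=O)CC(=O)c1c(O)cc(OCc2ccccc2)cc1OCc1ccccc1 | intermediate
26 | tert-butyl 2-[2,4-bis(benzyloxy)-6-hydroxybenzoyl]-3-(4-(benzyloxy)-3-{(2S)-5-(benzyloxy)-2-[4-(benzyloxy)phenyl]-7-methoxy-4-oxochroman-8-yl}phenyl)prop-2-enoate (E/Z mixture) | COc1cc(OCc2ccccc2)c2c(c1-c1cc(C=C(C(=O)OC(C)(C)C)C(=O)c3c(O)cc(OCc4ccccc4)cc3OCc3ccccc3)ccc1OCc1ccccc1)O[C@H](c1ccc(OCc3ccccc3)cc1)CC2=O | intermediate
27 | tert-butyl (2S)-5,7-bis(benzyloxy)-2-(4-(benzyloxy)-3-{(2S)-5-(benzyloxy)-2-[4-(benzyloxy)phenyl]-7-methoxy-4-oxochroman-8-yl}phenyl)-4-oxochromane-3-carboxylate (C3 epimerisable) | COc1cc(OCc2ccccc2)c2c(c1-c1cc([C@@H]3C(C(=O)OC(C)(C)C)C(=O)c4c(OCc5ccccc5)cc(OCc5ccccc5)cc4O3)ccc1OCc1ccccc1)O[C@H](c1ccc(OCc3ccccc3)cc1)CC2=O | intermediate (not isolated)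
28 | (2S)-5,7-bis(benzyloxy)-2-(4-(benzyloxy)-3-{(2S)-5-(benzyloxy)-2-[4-(benzyloxy)phenyl]-7-methoxy-4-oxochroman-8-yl}phenyl)chroman-4-one | COc1cc(OCc2ccccc2)c2c(c1-c1cc([C@@H]3CC(=O)c4c(OCc5ccccc5)cc(OCc5ccccc5)cc4O3)ccc1OCc1ccccc1)O[C@H](c1ccc(OCc3ccccc3)cc1)CC2=O | intermediate
29 | (2S)-5,7-dihydroxy-2-{4-hydroxy-3-[(2S)-5-hydroxy-2-(4-hydroxyphenyl)-7-methoxy-4-oxochroman-8-yl]phenyl}chroman-4-one | COc1cc(O)c2c(c1-c1cc([C@@H]3CC(=O)c4c(O)cc(O)cc4O3)ccc1O)O[C@H](c1ccc(O)cc1)CC2=O | target

**Step count**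
Total: 16 steps. Longest linear sequence: 14 steps (steps 1 to 11, then 14 to 16); steps 12 and 13 prepare the ring A fragment.

**Steps most likely to fail**

Step 3. What may go wrong: the ynol ether may rearrange or oligomerise faster than it adds, or regiocontrol may leak because the trimethoxyphenyl donor opposes the polarisation by oxygen. The fallback lowers the dienophile to the ketene acetal oxidation level, the classical partner of coumalates. It sets out from 7: purchased (2,4,6-trimethoxyphenyl)acetic acid F1 is converted with LiN(SiMe3)2 (2.2 equiv) and Me3SiCl into the ketene bis(trimethylsilyl) acetal F2. Heating F2 with 7 in PhMe should give, after cycloaddition (aryl-bearing carbon to pyrone C6), loss of CO2 and elimination of trimethylsilanol, methyl 4-(trimethylsilyloxy)-3-(2,4,6-trimethoxyphenyl)benzoate F3. Methanolysis (MeOH, catalytic K2CO3) gives methyl 4-hydroxy-3-(2,4,6-trimethoxyphenyl)benzoate F4, and iPr3SiCl with imidazole in DMF comes back to the route at 9.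

Step 5. What may go wrong: the unhindered C5''-side methyl ether may be cleaved instead of, or together with, the buttressed one, which would lead into the 6''-aryl chromone series. The fallback differentiates the two oxygens by alkylation instead of dealkylation. It sets out from 10: excess BCl3 (4 equiv, −78 °C to rt) removes both ketone-flanking methyl groups to give methyl 3-(3-acetyl-2,4-dihydroxy-6-methoxyphenyl)-4-[(triisopropylsilyl)oxy]benzoate F5. Bu4NF then frees methyl 3-(3-acetyl-2,4-dihydroxy-6-methoxyphenyl)-4-hydroxybenzoate F6. BnBr (2.1 equiv) with K2CO3 in DMF should benzylate the ring B phenol and the less hindered C5''-side phenol, leaving the hydrogen-bonded phenol beside the biaryl bond free, to give methyl 3-[3-acetyl-4-(benzyloxy)-2-hydroxy-6-methoxyphenyl]-4-(benzyloxy)benzoate F7. Me2NCH(OMe)2 and then HCl close the chromone through that phenol via the enaminone methyl 4-(benzyloxy)-3-{4-(benzyloxy)-3-[(2E)-3-(dimethylamino)prop-2-enoyl]-2-hydroxy-6-methoxyphenyl}benzoate F8. The fallback comes back to the route at 18, so steps 6 to 8 are replaced.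

Step 15. What may go wrong: the activated alkylidene may close outside the chiral catalyst (background oxa-Michael addition during or after the condensation), or ring C may open and reclose during the acidic decarboxylation; both lower the selectivity at C2. The fallback gives up catalyst control and separates at the diastereomer level. It sets out from 26: Et3N (0.2 equiv) in PhMe closes ring C without facial preference to 27 and its C2 epimer, the (2R)-configured tert-butyl ester F9. TsOH·H2O at 80 °C then gives 28 together with its (2R,2''S) epimer F10. The two are diastereomers because C2'' is already fixed, and they are separated by preparative HPLC, on a chiral stationary phase if needed. The (2S,2''S) isomer is 28, where the route is rejoined.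

**Further compounds**
F1 | step 3 | (2,4,6-trimethoxyphenyl)acetic acid | COc1cc(OC)c(CC(=O)O)c(OC)c1
F2 | step 3 | {[2-(2,4,6-trimethoxyphenyl)ethene-1,1-diyl]bis(oxy)}bis(trimethylsilane) | COc1cc(OC)c(C=C(O[Si](C)(C)C)O[Si](C)(C)C)c(OC)c1
F3 | step 3 | methyl 4-(trimethylsilyloxy)-3-(2,4,6-trimethoxyphenyl)benzoate | COC(=O)c1ccc(O[Si](C)(C)C)c(-c2c(OC)cc(OC)cc2OC)c1
F4 | step 3 | methyl 4-hydroxy-3-(2,4,6-trimethoxyphenyl)benzoate | COC(=O)c1ccc(O)c(-c2c(OC)cc(OC)cc2OC)c1
F5 | step 5 | methyl 3-(3-acetyl-2,4-dihydroxy-6-methoxyphenyl)-4-[(triisopropylsilyl)oxy]benzoate | COC(=O)c1ccc(O[Si](C(C)C)(C(C)C)C(C)C)c(-c2c(OC)cc(O)c(C(C)=O)c2O)c1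
F6 | step 5 | methyl 3-(3-acetyl-2,4-dihydroxy-6-methoxyphenyl)-4-hydroxybenzoate | COC(=O)c1ccc(O)c(-c2c(OC)cc(O)c(C(C)=O)c2O)c1
F7 | step 5 | methyl 3-[3-acetyl-4-(benzyloxy)-2-hydroxy-6-methoxyphenyl]-4-(benzyloxy)benzoate | COC(=O)c1ccc(OCc2ccccc2)c(-c2c(OC)cc(OCc3ccccc3)c(C(C)=O)c2O)c1
F8 | step 5 | methyl 4-(benzyloxy)-3-{4-(benzyloxy)-3-[(2E)-3-(dimethylamino)prop-2-enoyl]-2-hydroxy-6-methoxyphenyl}benzoate | COC(=O)c1ccc(OCc2ccccc2)c(-c2c(OC)cc(OCc3ccccc3)c(C(=O)/C=C/N(C)C)c2O)c1
F9 | step 15 | tert-butyl (2R)-5,7-bis(benzyloxy)-2-(4-(benzyloxy)-3-{(2S)-5-(benzyloxy)-2-[4-(benzyloxy)phenyl]-7-methoxy-4-oxochroman-8-yl}phenyl)-4-oxochromane-3-carboxylate | COc1cc(OCc2ccccc2)c2c(c1-c1cc([C@H]3C(C(=O)OC(C)(C)C)C(=O)c4c(OCc5ccccc5)cc(OCc5ccccc5)cc4O3)ccc1OCc1ccccc1)O[C@H](c1ccc(OCc3ccccc3)cc1)CC2=O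
F10 | step 15 | (2R)-5,7-bis(benzyloxy)-2-(4-(benzyloxy)-3-{(2S)-5-(benzyloxy)-2-[4-(benzyloxy)phenyl]-7-methoxy-4-oxochroman-8-yl}phenyl)chroman-4-one | COc1cc(OCc2ccccc2)c2c(c1-c1cc([C@H]3CC(=O)c4c(OCc5ccccc5)cc(OCc5ccccc5)cc4O3)ccc1OCc1ccccc1)O[C@H](c1ccc(OCc3ccccc3)cc1)CC2=O
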